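Assumption: the target SMILES has no stereocentre, so the compound is achiral and there is no enantiomer to control; the sp3 centres in 7, 8 and 9 are racemic and are erased when the furan aromatises.

**Retrosynthetic overview**
1. Target 12 ⇒ bromobenzofuran 10 + 4-hydroxyphenylboronic acid 11 (Suzuki, last, so the free phenol never needs protection).
2. 10 ⇒ phenol 5 + γ-bromo-β-keto ester 8: the C3a–C3 bond joins the phenol ortho-carbon to C4 of the keto ester used as an enolonium (α-keto cation) equivalent; O1–C2 closes in the same pot by cyclodehydration.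
3. 5 ⇒ symmetric dibromide 2 (mono Br/Li exchange, borylation, oxidation) ⇒ 2,6-dibromo-4-methoxyphenol 1.
4. 8 ⇒ methyl 3-oxopentanoate 6 (γ-bromination).
5. Ring order: the central benzene ring is bought, the furan ring is formed in step 4, the outer phenol ring is attached in step 5.

**Route**

Step 1
Reactants: 1 2,6-dibromo-4-methoxyphenol
Product: 2 1,3-dibromo-2,5-dimethoxybenzene
Conditions: MeI (1.5 equiv), K2CO3, acetone, reflux
Reagents that add atoms: iodomethane, CI
Why: Williamson O-methylation of an acidic 2,6-dibromophenol whose phenoxide can only react at oxygen; no stereocentre is formed.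

Step 2
Reactants: 2 1,3-dibromo-2,5-dimethoxybenzene
Product: 5 3-bromo-2,5-dimethoxyphenol, via aryllithium 3 (not isolated), via lithium aryltrimethoxyborate 4 (not isolated)
Conditions: n-BuLi (1.0 equiv), THF, −78 °C; B(OMe)3, −78 °C → rt; AcOH then 30% H2O2, 0 °C → rt
Reagents that add atoms: hydrogen peroxide, OO (the phenol oxygen of 5); n-butyllithium, [Li]CCCC (lithium of 3 and 4 only); trimethyl borate, COB(OC)OC (boron and methoxy groups of 4 only)
Why: The two C–Br bonds of symmetric 2 are equivalent, so one equivalent of n-BuLi gives a single ortho-methoxy-stabilised aryllithium by halogen–lithium exchange, which is borylated and then oxidised with 1,2-aryl migration (boronate oxidation) to the phenol; no stereocentre is formed.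

Step 3
Reactants: 6 methyl 3-oxopentanoate
Product: 8 methyl 4-bromo-3-oxopentanoate (racemic), via 2-bromo keto ester 7 (not isolated)
Conditions: Br2 (1.0 equiv), CHCl3, 0 °C → rt, 16 h; used crude
Reagents that add atoms: bromine, BrBr
Why: Electrophilic bromination of a β-keto ester in a non-basic solvent, where the kinetically formed 2-bromo isomer equilibrates under the HBr released to the 4-bromo (γ) ketone; the new centre is racemic and is destroyed in step 4.

Step 4
Reactants: 5 3-bromo-2,5-dimethoxyphenol; 8 methyl 4-bromo-3-oxopentanoate (1.3 equiv)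
Product: 10 methyl 2-(6-bromo-4,7-dimethoxy-3-methyl-1-benzofuran-2-yl)acetate, via 2-hydroxyaryl ketone 9 (not isolated)
Conditions: TiCl4 (1.1 equiv), (CF3)2CHOH, 0 → 55 °C
Reagents that add atoms: none
Why: Proposed new method: TiCl4 binds the phenol and chelates the β-keto ester as its enol, and ionisation of the C4–Br bond allylic to that enol (helped by the fluorinated alcohol) gives a titanium oxyallyl cation that is an enolonium at C4 while the ester-bearing C2 terminus stays enolate-like; it is captured by C6 of the titanium-bound phenol, the only free ortho position, so that two normally nucleophilic α-carbons (phenol ortho-C and ketone α′-C) are joined, after which ketone 9 closes through its phenol oxygen and loses water to the aromatic furan, erasing the racemic centre; the closest known reaction type is the TiCl4-promoted one-pot Friedel–Crafts-type alkylation/cyclodehydration of phenols with simple α-haloketones in fluorinated alcohols, extended here to a γ-bromo-β-keto ester.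

Step 5
Reactants: 10 methyl 2-(6-bromo-4,7-dimethoxy-3-methyl-1-benzofuran-2-yl)acetate; 11 4-hydroxyphenylboronic acid
Product: 12 phenylcandilide B
Conditions: XPhos Pd G3 (2 mol %), K3PO4 (3 equiv), THF/H2O (4:1), 45 °C
Reagents that add atoms: none
Why: Suzuki–Miyaura coupling of an electron-rich, ortho-methoxy aryl bromide with a free-phenol boronic acid, using a dialkylbiarylphosphine catalyst so that it runs at a temperature and with a base mild enough to spare the methyl ester; no stereocentre is formed.

**Compound list**
1 | 2,6-dibromo-4-methoxyphenol | COc1cc(Br)c(O)c(Br)c1 | starting material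
2 | 1,3-dibromo-2,5-dimethoxybenzene | COc1cc(Br)c(OC)c(Br)c1 | intermediate
3 | (3-bromo-2,5-dimethoxyphenyl)lithium | [Li]c1cc(OC)cc(Br)c1OC | intermediate
4 | lithium (3-bromo-2,5-dimethoxyphenyl)trimethoxyborate | [Li+].CO[B-](OC)(OC)c1cc(OC)cc(Br)c1OC | intermediate
5 | 3-bromo-2,5-dimethoxyphenol | COc1cc(O)c(OC)c(Br)c1 | intermediate
6 | methyl 3-oxopentanoate | CCC(=O)CC(=O)OC | starting material
7 | methyl 2-bromo-3-oxopentanoate (racemic) | CCC(=O)C(Br)C(=O)OC | intermediate
8 | methyl 4-bromo-3-oxopentanoate (racemic) | CC(Br)C(=O)CC(=O)OC | intermediate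
9 | methyl 4-(4-bromo-2-hydroxy-3,6-dimethoxyphenyl)-3-oxopentanoate (racemic) | COC(=O)CC(=O)C(C)c1c(O)c(OC)c(Br)cc1OC | intermediate
10 | methyl 2-(6-bromo-4,7-dimethoxy-3-methyl-1-benzofuran-2-yl)acetate | COC(=O)Cc1oc2c(OC)c(Br)cc(OC)c2c1C | intermediate
11 | 4-hydroxyphenylboronic acid | OB(O)c1ccc(O)cc1 | starting material
12 | phenylcandilide B, methyl 2-[6-(4-hydroxyphenyl)-4,7-dimethoxy-3-methyl-1-benzofuran-2-yl]acetate | COC(=O)Cc1oc2c(OC)c(-c3ccc(O)cc3)cc(OC)c2c1C | target

**Count**
Total steps: 5. Longest linear sequence: 4 (steps 1, 2, 4, 5); step 3 is a one-step side branch.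

**Three steps most likely to fail**

Step 4 is the main risk. The phenol may attack the ketone carbonyl of 8 instead (Pechmann-type path to a 4-(1-bromoethyl)coumarin), it may react at the position para to OH, or 8 may self-condense. The fallback keeps the same bond but masks the ketone and makes ionisation easy. It sets out from 8: HC(OMe)3 with catalytic H2SO4 in MeOH gives the enol ether methyl (2E)-4-bromo-3-methoxypent-2-enoate F1. Silver trifluoroacetate in CH2Cl2 at −20 °C ionises F1 to a 2-methoxyallyl cation, whose methyl-bearing terminus alkylates 5 at its free ortho carbon to give methyl (2E)-4-(4-bromo-2-hydroxy-3,6-dimethoxyphenyl)-3-methoxypent-2-enoate F2. Catalytic TsOH in toluene at 80 °C then adds the phenol oxygen to the enol ether and expels methanol, and the route is rejoined at 10.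

Step 5 is the second risk: aqueous base may partly saponify the methyl ester while the coupling of the hindered bromide is still running. The fallback stops protecting the ester. It sets out from 10, which is coupled with 11 under Pd(dppf)Cl2 and aqueous KOH in dioxane at 90 °C so that hydrolysis goes to completion, giving after acidification 2-[6-(4-hydroxyphenyl)-4,7-dimethoxy-3-methyl-1-benzofuran-2-yl]acetic acid F3. Fischer esterification (MeOH, catalytic H2SO4, reflux) leaves the phenol untouched and comes back to the route at 12.

Step 2 is the third risk: the exchange may scramble (double exchange, or butylation of the aryllithium by the butyl bromide formed), or the one-pot oxidation may be incomplete. The fallback avoids organolithium chemistry. It sets out from 2, which undergoes palladium-catalysed Miyaura mono-borylation (B2pin2 0.9 equiv, Pd(dppf)Cl2, KOAc, dioxane, 80 °C) to give 2-(3-bromo-2,5-dimethoxyphenyl)-4,4,5,5-tetramethyl-1,3,2-dioxaborolane F4, separated from unreacted 2. Oxidation with H2O2/NaOH in THF at 0 °C returns to the route at 5.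

**Further compounds**
F1 | step 4 | methyl (2E)-4-bromo-3-methoxypent-2-enoate (racemic) | COC(=O)/C=C(/OC)C(C)Br
F2 | step 4 | methyl (2E)-4-(4-bromo-2-hydroxy-3,6-dimethoxyphenyl)-3-methoxypent-2-enoate (racemic) | COC(=O)/C=C(/OC)C(C)c1c(O)c(OC)c(Br)cc1OC
F3 | step 5 | 2-[6-(4-hydroxyphenyl)-4,7-dimethoxy-3-methyl-1-benzofuran-2-yl]acetic acid | OC(=O)Cc1oc2c(OC)c(-c3ccc(O)cc3)cc(OC)c2c1C
F4 | step 2 | 2-(3-bromo-2,5-dimethoxyphenyl)-4,4,5,5-tetramethyl-1,3,2-dioxaborolane | COc1cc(Br)c(OC)c(B2OC(C)(C)C(C)(C)O2)c1
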